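(The earlier runs and the new flask stem from a simulated flask with constants of no real substance, and the scatter is random.)

Set what the noon flask has lost against what it shows: by 3.00 h the free starting complex is down by 83.1% of the charge, while the reading of complex with one exchanged stands at 41.9%.

- noon: starting complex 2.9 M; gas 180 mM (held); temperature 60 °C; the very flask that is asked about, followed so far
- flask: starting complex 2.9 M; gas 180 mM (held); temperature 60 °C; time 10 h

noon run (percent of the starting complex charged)

| time / h | complex with one exchanged / % | starting complex / % |
|---|---|---|
| 0.500 | 12.1 | 77.2 |
| 1.50 | 30.3 | 39.7 |
| 3.00 | 41.9 | 16.9 |
| 4.00 | 43.2 | 12.2 |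
| 6.00 | 44.0 | 7.4 |
| 8.00 | 42.6 | 5.9 |

(each reading ± 0.5 percentage points)

- north-east: at 10 h raise the temperature by 15 K, then wait 3.0 h
- west: change nothing and wait 3.0 h more
- north: at 10 h take out 90% of the leaving ligand then present, then wait 3.0 h

- what is added takes up no volume worth counting
- the earlier runs were read with a standard deviation of 0.5 percentage points
- at the start none of the gas is in solution
- a reading or a percentage of complex with one exchanged counts all its forms, free or not
- the earlier runs do not show what temperature does; that part of a forecast is a guess
- a reading of starting complex is of its free form alone

* complex with one exchanged, in percent of the starting complex first charged, at 10 h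
* the remedy with the largest gain of complex with one exchanged, or "none" below 2 percentage points (north-east / west / north / none)
* complex with one exchanged present, in percent of the starting complex first charged, after west
* complex with one exchanged present, in percent of the starting complex first charged, after north

Call the ratio of these two amounts the return, a selectivity for complex with one exchanged, and read it as 0.504. Reckon it again from the later readings: 0.475 at 6.00 h and 0.453 at 8.00 h. The return slips late, so multiply it by the share lost to bracket the flask at 10 h.

For a loose bound from above, keep the early return and let the whole charge go: 50.4%. To tighten it, keep the last return and let the starting complex fall on at its last pace to 4.40%, which gives 43.3%. For the bound from below, let the return slip by its last step again and hold the starting complex at its last reading, which gives 40.5%. Commit to the middle, 41.9%.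

The forecast gives 41.2%, inside this bracket but not at its middle, with 39.3% after west and 42.8% after north, and chooses north: “Heating is a guess and probably doesn't help, so north is best.”

The flask gives 42.0% at 10 h. North-east brings a gain of 5.4 percentage points, so the best remedy is north-east, while west ends at 41.5% and north at 34.8%.

    gas ⇌ incoming ligand, rate k1*(csat - [incoming ligand]) (kL = 7.90 /h)
    complex with one exchanged + incoming ligand ⇌ leaving ligand + complex with two exchanged (K = 7.90, k = 33.0 /M/h, Ea = 72.0 kJ/mol, ΔH = −71.0 kJ/mol)
    starting complex + complex with one exchanged ⇌ idle adduct, settled at all times (K = 5.90 /M, ΔH = −39.0 kJ/mol)
    starting complex + incoming ligand ⇌ leaving ligand + complex with one exchanged (K = 54.0, k = 4.30 /M/h, Ea = 71.0 kJ/mol, ΔH = −9.00 kJ/mol)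
    complex with one exchanged ⇌ isomer of the product (K = 1.00, k = 0.430 /h, Ea = 95.0 kJ/mol, ΔH = −22.0 kJ/mol)
    (constants at 60 °C)

With 6.1% of the starting complex still free, the early return gives 47.3%, which is 5.3 points above the flask; its return has become 0.447.

Take the repeat at 35 °C, with 23% of its starting complex free at the end: the early return gives 38.8%. The computed repeat holds 36.4%.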